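I began at early times, with these flasks, readings and questions.

| flask | L | G | remark | time |
|---|---|---|---|---|
| maple | 20 mM | 24 mM | run made earlier |  |
| larch | 10 mM | 24 mM | run made earlier |  |
| cedar | 15 mM | 24 mM | run made earlier |  |
| epsilon | 20 mM | 24.0 mM | a single well-mixed tank run continuously and read at steady state, 2.5 min in it on average |  |
| theta | 20 mM | 24.0 mM | a closed flask charged with all of it at once and left for 2.5 min | 2.5 min |
| delta | 20 mM | 24.0 mM | a single well-mixed tank run continuously and read at steady state, 12.5 min in it on average |  |
| eta | 20 mM (fed, over 2.50 min) | 24.0 mM | a stirred flask in which L is dosed at a steady rate over 2.50 min without added volume, worked up at 2.5 min | 2.5 min |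

| run | time / min | X / % | E / % | Z / % |
|---|---|---|---|---|
| maple | 0.200 | 4 | 7 | 0 |
| maple | 0.333 | 3 | 9 | 0 |
| maple | 0.500 | 4 | 11 | 0 |
| maple | 0.667 | 4 | 14 | 0 |
| maple | 1.00 | 7 | 22 | 1 |
| maple | 1.50 | 8 | 32 | 0 |
| maple | 2.50 | 15 | 38 | 0 |
| larch | 0.167 | 7 | 6 | 1 |
| larch | 0.417 | 6 | 9 | 1 |
| larch | 0.667 | 10 | 10 | 3 |
| larch | 1.00 | 14 | 14 | 1 |
| larch | 1.50 | 15 | 20 | 0 |
| larch | 2.00 | 17 | 24 | 4 |
| larch | 2.50 | 19 | 27 | 0 |
| cedar | 0.333 | 6 | 8 | 0 |
| cedar | 0.667 | 13 | 14 | 2 |
| cedar | 1.00 | 10 | 22 | 0 |
| cedar | 1.33 | 14 | 24 | 1 |
| cedar | 2.00 | 14 | 29 | 0 |
| cedar | 2.50 | 17 | 35 | 1 |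

(standard deviation of a reading: 2 percentage points)

- in percentages every species weighs as the L in it: one E counts as two
- the stated concentrations are those of everything mixed, before any reaction; amounts are the same in each set-up
- the feed brings no volume worth counting
- the earlier runs were made in a closed, stirred flask

1. the set-up with the highest share of X in all that became X or E or Z or Q, at the outlet or at the end ("none" if the first two lie within 2 percentage points) (epsilon / theta / delta / eta / none)
2. share of X in all that became X or E or Z or Q, at the outlet or at the end, epsilon
3. share of X in all that became X or E or Z or Q, at the outlet or at the end, theta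
4. share of X in all that became X or E or Z or Q, at the outlet or at the end, delta
5. share of X in all that became X or E or Z or Q, at the outlet or at the end, eta

All three earlier runs were read at nearly the same early time, 0.667 min, and at 2.50 min. Summed over the runs, X to E stood at 0.711 early and at 0.510 late, so the ratio fell while L was being used up. I read this as X being lost to something unread, probably Q.

X formed at a steady rate is on average half as old as the run, so I divided the logarithm of that fall by half the interval. This gave the loss constant of X, the fraction of standing X that goes per minute: 0.362 min⁻¹. Multiplied by the time in the vessel, it counts the turnovers of X.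

My objection was that each reading scatters by 2 percentage points, so the constant is rough. I therefore tested the conclusion with half of it.

For theta, the maple readings with the unseen Q restored gave me a share of 24.7 %. Delta holds 4.52 turnovers, and a tank keeps one part in one plus that number, 18.1 %. Applied to the forecast's own 47 %, this gives about 8.51 %. With the halved constant it gives 14.4 %, still below my theta. In eta, X is born late, on average about 0.833 min before the end, so 74.0 % survives, and L stands low as well. I therefore committed to eta.

The forecast chose delta, with 32 % for epsilon, 28 % for theta, 47 % for delta and 38 % for eta, on the ground that “low standing L favours X”.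

The flasks gave 18.6 % for epsilon, 19.6 % for theta, 7.97 % for delta and 30.3 % for eta, so the best was eta. The scheme runs through D, a species formed on the way:

    L + G → D (k = 0.239 L mol⁻¹ s⁻¹)
    D → X (k = 0.109 s⁻¹)
    L + D → E (k = 6.69 L mol⁻¹ s⁻¹)
    D → Z (k = 0.00189 s⁻¹)
    X → Q (k = 0.00865 s⁻¹)

In delta, with L standing at 5.37 mM and G at 12.2 mM, D went on to X and E while X, with a half-life of 1.3 min on its way to Q, sat through 6.49 turnovers by that half-life, against 4.52 by my constant, and its share came to 7.97 %. In eta, L reached 12.6 mM at its highest and the share came to 30.3 % at 2.5 min, a time worth 1.30 turnovers by the constant of X to Q, though X formed late in the dosing sat through fewer; when eta was left to 25.0 min, worth 13.0 such turnovers, its share stood at 0.437 %.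

All runs are simulated with made-up constants; the scatter is artificial.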